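**Retrosynthetic overview**
1. Target 22 ⇐ 21 (removal of the O-5' allyl group) ⇐ 20 (prenylation of C-6, the last free carbon of ring A).
2. Ring-B pyran (last ring): 20 ⇐ isopropenyl ether 17 + ethyl vinyl ether as a two-carbon acetylene equivalent, by a cationic [4+2] annulation that forms C-3''–C-2'' and C-4''–C-3' and keeps the O-4'–C-2'' bond of the precursor.
3. Enabling feature: in ring B, O-4' has a single free ortho carbon, C-3', which lies between O-4' and the furan oxygen on C-2' (the other ortho carbon, C-5', is oxygenated), so a cation tethered to O-4' can only close the pyran at this doubly oxygen-activated carbon.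
4. Furan ring: 16 ⇐ 2'-hydroxyisoflavone 15 (DDQ); C-3–C-1' bond ⇐ Suzuki–Miyaura coupling of 3-iodochromone 6 with arylboronate 13.
5. Ring order: ring-A pyran (chelation-directed propargyl Claisen on the acetophenone) → pyranone → coupling → furan → ring-B pyran.

Key step: step 13

Remark: the target has no stereocentre, so no stereocontrol is needed. Numbering follows isoflavone usage: pyranone O-1, C-2 to C-8a; ring B C-1' to C-6'; furan oxygen between C-2 and C-2'; ring-B pyran O(4')–C-2''–C-3''–C-4''–C-3'.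

**Route**

Step 1
Reactants: 1 1-(2,4,6-trihydroxyphenyl)ethan-1-one
Product: 2 1-[2,6-dihydroxy-4-(2-methylbut-3-yn-2-yloxy)phenyl]ethan-1-one
Conditions: 3-chloro-3-methylbut-1-yne, K2CO3, KI, CuI (cat.), acetone, 56 °C
Reagents that add atoms: 3-chloro-3-methylbut-1-yne, CC(C)(Cl)C#C
Why: The 4-OH is the only hydroxyl not hydrogen-bonded to the acetyl group and the most acidic, so copper-assisted Williamson etherification with the tertiary propargylic chloride should occur there selectively.

Step 2
Reactants: 2 1-[2,6-dihydroxy-4-(2-methylbut-3-yn-2-yloxy)phenyl]ethan-1-one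
Product: 3 1-[2-hydroxy-6-(methoxymethoxy)-4-(2-methylbut-3-yn-2-yloxy)phenyl]ethan-1-one
Conditions: MOMCl (1.1 equiv), i-Pr2NEt, CH2Cl2, 0 °C
Reagents that add atoms: chloromethyl methyl ether, COCCl
Why: The two remaining hydroxyls are equivalent, and once one is alkylated the other is locked in a strong hydrogen bond to the ketone, so a single mono-methoxymethyl ether should form (Williamson-type O-alkylation).

Step 3
Reactants: 3 1-[2-hydroxy-6-(methoxymethoxy)-4-(2-methylbut-3-yn-2-yloxy)phenyl]ethan-1-one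
Product: 4 1-[5-hydroxy-7-(methoxymethoxy)-2,2-dimethyl-2H-chromen-6-yl]ethan-1-one
Conditions: PhNEt2, 190 °C
Reagents that add atoms: none
Why: The aryl propargyl ether Claisen sequence ([3,3] shift, 1,5-hydrogen shift, oxa-6π electrocyclisation) should close the 2,2-dimethyl-2H-pyran onto the carbon ortho to the chelated hydroxyl, the site favoured by the bond fixation of the O–H···O=C chelate, as in the classical conversion of 2-hydroxy-4-propargyloxyacetophenones into 6-acetyl-5-hydroxychromenes.

Step 4
Reactants: 4 1-[5-hydroxy-7-(methoxymethoxy)-2,2-dimethyl-2H-chromen-6-yl]ethan-1-one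
Product: 6 3-iodo-5-(methoxymethoxy)-8,8-dimethyl-4H,8H-pyrano[2,3-h]chromen-4-one, via enaminone 5 (not isolated)
Conditions: Me2NCH(OMe)2, 95 °C; then I2, CHCl3, 23 °C
Reagents that add atoms: N,N-dimethylformamide dimethyl acetal, COC(OC)N(C)C; iodine, II
Why: Condensation gives the enaminone, and iodine then induces cyclisation of the single free phenol onto it with loss of dimethylamine (enaminone iodocyclisation to a 3-iodochromone), which places the pyranone oxygen next to the pyran-bearing carbon.

Step 5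
Reactants: 7 5-bromo-2,4-dihydroxybenzaldehyde
Product: 8 5-bromo-2,4-bis(methoxymethoxy)benzaldehyde
Conditions: MOMCl (3 equiv), i-Pr2NEt, CH2Cl2, 0 to 40 °C
Reagents that add atoms: chloromethyl methyl ether, COCCl
Why: Williamson-type protection of both phenols with excess reagent, which should also overcome the hydrogen bond of the 2-OH to the aldehyde.

Step 6
Reactants: 8 5-bromo-2,4-bis(methoxymethoxy)benzaldehyde
Product: 10 5-bromo-2,4-bis(methoxymethoxy)phenol, via aryl formate 9 (not isolated)
Conditions: mCPBA, CH2Cl2, 23 °C; then K2CO3 (cat.), MeOH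
Reagents that add atoms: 3-chloroperoxybenzoic acid, OOC(=O)c1cccc(Cl)c1
Why: Baeyer–Villiger oxidation of the electron-rich benzaldehyde with aryl migration (Dakin-type) should give the formate, which mild methanolysis converts into the phenol that becomes O-5'.

Step 7
Reactants: 10 5-bromo-2,4-bis(methoxymethoxy)phenol
Product: 11 1-bromo-2,4-bis(methoxymethoxy)-5-(prop-2-en-1-yloxy)benzene
Conditions: allyl bromide, K2CO3, DMF, 23 °C
Reagents that add atoms: allyl bromide, C=CCBr
Why: Williamson allylation of the only free phenol installs an O-5' protecting group that is orthogonal to the methoxymethyl ethers and should tolerate DDQ, base and Lewis acid.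

Step 8
Reactants: 11 1-bromo-2,4-bis(methoxymethoxy)-5-(prop-2-en-1-yloxy)benzene
Product: 13 2-[2,4-bis(methoxymethoxy)-5-(prop-2-en-1-yloxy)phenyl]-4,4,5,5-tetramethyl-1,3,2-dioxaborolane, via aryllithium 12 (not isolated)
Conditions: n-BuLi, THF, −78 °C; then 2-isopropoxy-4,4,5,5-tetramethyl-1,3,2-dioxaborolane, −78 to 0 °C
Reagents that add atoms: 2-isopropoxy-4,4,5,5-tetramethyl-1,3,2-dioxaborolane, CC(C)OB1OC(C)(C)C(C)(C)O1
Why: Bromine–lithium exchange at −78 °C should outrun any deprotonation, and the aryllithium is trapped by the borate to give the pinacol boronate.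

Step 9
Reactants: 6 3-iodo-5-(methoxymethoxy)-8,8-dimethyl-4H,8H-pyrano[2,3-h]chromen-4-one; 13 2-[2,4-bis(methoxymethoxy)-5-(prop-2-en-1-yloxy)phenyl]-4,4,5,5-tetramethyl-1,3,2-dioxaborolane
Product: 14 3-[2,4-bis(methoxymethoxy)-5-(prop-2-en-1-yloxy)phenyl]-5-(methoxymethoxy)-8,8-dimethyl-4H,8H-pyrano[2,3-h]chromen-4-one
Conditions: Pd(dppf)Cl2 (5 mol %), Na2CO3, 1,4-dioxane/H2O, 80 °C
Reagents that add atoms: none
Why: Suzuki–Miyaura coupling of 3-iodochromones with arylboron reagents is the standard isoflavone assembly, and the dppf complex with a mild carbonate base is chosen so that the allyl ether should survive.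

Step 10
Reactants: 14 3-[2,4-bis(methoxymethoxy)-5-(prop-2-en-1-yloxy)phenyl]-5-(methoxymethoxy)-8,8-dimethyl-4H,8H-pyrano[2,3-h]chromen-4-one
Product: 15 3-[2,4-dihydroxy-5-(prop-2-en-1-yloxy)phenyl]-5-hydroxy-8,8-dimethyl-4H,8H-pyrano[2,3-h]chromen-4-one
Conditions: HCl (cat.), MeOH/THF, 45 °C
Reagents that add atoms: none
Why: Acid-catalysed acetal exchange with methanol should remove the three methoxymethyl groups, while the allyl ether and the 2H-pyran tolerate dilute methanolic acid.

Step 11
Reactants: 15 3-[2,4-dihydroxy-5-(prop-2-en-1-yloxy)phenyl]-5-hydroxy-8,8-dimethyl-4H,8H-pyrano[2,3-h]chromen-4-one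
Product: 16 5,4'-dihydroxy-5'-allyloxy-7,8-(2,2-dimethylpyrano)coumaronochromone
Conditions: DDQ (1.1 equiv), 1,4-dioxane, 23 to 60 °C
Reagents that add atoms: none
Why: DDQ-mediated dehydrogenative cyclisation of a 2'-hydroxyisoflavone to a coumaronochromone: the electron-rich ring B is oxidised, O-2' adds to C-2 and re-aromatisation closes the furan.

Step 12
Reactants: 16 5,4'-dihydroxy-5'-allyloxy-7,8-(2,2-dimethylpyrano)coumaronochromone
Product: 17 5-hydroxy-4'-(prop-1-en-2-yloxy)-5'-allyloxy-7,8-(2,2-dimethylpyrano)coumaronochromone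
Conditions: 2-bromopropene, CuI (10 mol %), N,N-dimethylglycine (20 mol %), Cs2CO3, 1,4-dioxane, 80 °C (sealed tube)
Reagents that add atoms: 2-bromopropene, CC(Br)=C
Why: Copper-catalysed Ullmann-type O-vinylation of a phenol with a vinyl bromide; the 5-OH is deactivated by its hydrogen bond to the C-4 carbonyl, so only O-4' should couple.

Step 13
Reactants: 17 5-hydroxy-4'-(prop-1-en-2-yloxy)-5'-allyloxy-7,8-(2,2-dimethylpyrano)coumaronochromone
Product: 20 5-hydroxy-5'-allyloxy-7,8:4',3'-bis(2,2-dimethylpyrano)coumaronochromone, via acetoxy ketal 18 (not isolated), via 4''-ethoxychroman 19 (not isolated)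
Conditions: AcOH, pyridinium p-toluenesulfonate (cat.), CH2Cl2, 0 °C, evaporate; ethyl vinyl ether (3 equiv), Me3SiOTf (10 mol %), CH2Cl2, −78 °C, then Et3N; pyridinium p-toluenesulfonate, PhMe, 80 °C
Reagents that add atoms: ethyl vinyl ether, C=COCC
Why: Proposed new method: acetic acid adds across the enol ether to give acetoxy ketal 18, whose acetate is ionised by Me3SiOTf to the aryloxocarbenium ion on O-4'; ethyl vinyl ether attacks it through its CH2 terminus (bond C-3''–C-2''), the resulting ethoxycarbenium ion is captured by C-3' in an intramolecular Friedel–Crafts alkylation (bond C-4''–C-3'), and the acid then eliminates ethanol from 19 to give the 2H-pyran. The closest known reaction types are the oxa-Povarov reaction of aryl oxocarbenium ions with alkenes to chromans, the Povarov reaction of N-aryl iminium ions with enol ethers, and the Lewis acid mediated addition of α-acetoxy ethers and ketals to enol ethers; new here are the ketone-derived cation, the vinyl ether as acetylene equivalent and the late-stage substrate. The six-membered ring closes by a 6-exo-trig attack of the arene carbon on the oxocarbenium carbon, the whole being a stepwise cationic [4+2] annulation. The only stereocentre formed, C-4'' of 19, is racemic and is erased by the elimination. Site selectivity is secured because C-3' is the only unsubstituted carbon ortho to O-4' (C-5' carries the allyl ether) and is activated by both flanking oxygens; chemoselectivity over the ring-A pyran alkene and the allyl group rests on the far higher nucleophilicity of the vinyl ether at −78 °C and on the absence of free strong acid.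

Step 14
Reactants: 20 5-hydroxy-5'-allyloxy-7,8:4',3'-bis(2,2-dimethylpyrano)coumaronochromone
Product: 21 5-hydroxy-6-(3-methylbut-2-en-1-yl)-5'-allyloxy-7,8:4',3'-bis(2,2-dimethylpyrano)coumaronochromone
Conditions: NaH, prenyl bromide, PhMe, 0 to 23 °C
Reagents that add atoms: 1-bromo-3-methylbut-2-ene (prenyl bromide), CC(C)=CCBr
Why: C-Alkylation of a sodium phenoxide in a non-polar solvent (ortho-prenylation) should go to C-6, the only free position of ring A and ortho to the phenoxide oxygen, while O-5' is masked as the allyl ether.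

Step 15
Reactants: 21 5-hydroxy-6-(3-methylbut-2-en-1-yl)-5'-allyloxy-7,8:4',3'-bis(2,2-dimethylpyrano)coumaronochromone
Product: 22 5,5'-dihydroxy-6-(3-methylbut-2-en-1-yl)-7,8:4',3'-bis(2,2-dimethylpyrano)coumaronochromone (CNP0323631.0)
Conditions: Pd(PPh3)4 (5 mol %), morpholine, THF, 23 °C
Reagents that add atoms: none
Why: Tsuji–Trost-type deallylation, in which zerovalent palladium ionises the aryl allyl ether and morpholine captures the allyl fragment, should leave the prenyl group and both 2H-pyrans untouched.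

**Compound list**
1 | 1-(2,4,6-trihydroxyphenyl)ethan-1-one | CC(=O)c1c(O)cc(O)cc1O | starting material
2 | 1-[2,6-dihydroxy-4-(2-methylbut-3-yn-2-yloxy)phenyl]ethan-1-one | CC(=O)c1c(O)cc(OC(C)(C)C#C)cc1O | intermediate
3 | 1-[2-hydroxy-6-(methoxymethoxy)-4-(2-methylbut-3-yn-2-yloxy)phenyl]ethan-1-one | CC(=O)c1c(O)cc(OC(C)(C)C#C)cc1OCOC | intermediate
4 | 1-[5-hydroxy-7-(methoxymethoxy)-2,2-dimethyl-2H-chromen-6-yl]ethan-1-one | CC(=O)c1c(O)c2C=CC(C)(C)Oc2cc1OCOC | intermediate
5 | (E)-3-(dimethylamino)-1-[5-hydroxy-7-(methoxymethoxy)-2,2-dimethyl-2H-chromen-6-yl]prop-2-en-1-one | CN(C)/C=C/C(=O)c1c(O)c2C=CC(C)(C)Oc2cc1OCOC | intermediate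
6 | 3-iodo-5-(methoxymethoxy)-8,8-dimethyl-4H,8H-pyrano[2,3-h]chromen-4-one | O=c1c(I)coc2c3C=CC(C)(C)Oc3cc(OCOC)c12 | intermediate
7 | 5-bromo-2,4-dihydroxybenzaldehyde | O=Cc1cc(Br)c(O)cc1O | starting material
8 | 5-bromo-2,4-bis(methoxymethoxy)benzaldehyde | O=Cc1cc(Br)c(OCOC)cc1OCOC | intermediate
9 | 5-bromo-2,4-bis(methoxymethoxy)phenyl formate | O=COc1cc(Br)c(OCOC)cc1OCOC | intermediate
10 | 5-bromo-2,4-bis(methoxymethoxy)phenol | Oc1cc(Br)c(OCOC)cc1OCOC | intermediate
11 | 1-bromo-2,4-bis(methoxymethoxy)-5-(prop-2-en-1-yloxy)benzene | C=CCOc1cc(Br)c(OCOC)cc1OCOC | intermediate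
12 | [2,4-bis(methoxymethoxy)-5-(prop-2-en-1-yloxy)phenyl]lithium | [Li]c1cc(OCC=C)c(OCOC)cc1OCOC | intermediate
13 | 2-[2,4-bis(methoxymethoxy)-5-(prop-2-en-1-yloxy)phenyl]-4,4,5,5-tetramethyl-1,3,2-dioxaborolane | CC1(C)OB(OC1(C)C)c1cc(OCC=C)c(OCOC)cc1OCOC | intermediate
14 | 3-[2,4-bis(methoxymethoxy)-5-(prop-2-en-1-yloxy)phenyl]-5-(methoxymethoxy)-8,8-dimethyl-4H,8H-pyrano[2,3-h]chromen-4-one | O=c1c(-c2cc(OCC=C)c(OCOC)cc2OCOC)coc2c3C=CC(C)(C)Oc3cc(OCOC)c12 | intermediate
15 | 3-[2,4-dihydroxy-5-(prop-2-en-1-yloxy)phenyl]-5-hydroxy-8,8-dimethyl-4H,8H-pyrano[2,3-h]chromen-4-one | O=c1c(-c2cc(OCC=C)c(O)cc2O)coc2c3C=CC(C)(C)Oc3cc(O)c12 | intermediate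
16 | coumaronochromone (isoflavone with an oxygen joining C-2 and C-2') carrying 5-OH, a 2,2-dimethyl-2H-pyran fused at O-7/C-8, 4'-OH and 5'-O-allyl | Oc1cc2OC(C)(C)C=Cc2c2oc3oc4cc(O)c(OCC=C)cc4c3c(=O)c12 | intermediate
17 | 4'-O-isopropenyl (prop-1-en-2-yl) ether of 16 | Oc1cc2OC(C)(C)C=Cc2c2oc3oc4cc(OC(C)=C)c(OCC=C)cc4c3c(=O)c12 | intermediate
18 | 4'-O-(2-acetoxypropan-2-yl) ketal corresponding to 17 | Oc1cc2OC(C)(C)C=Cc2c2oc3oc4cc(OC(C)(C)OC(C)=O)c(OCC=C)cc4c3c(=O)c12 | intermediate
19 | racemic 4''-ethoxy-3'',4''-dihydro derivative of 20 (ring-B chroman, O-4'/C-3' fused) | Oc1cc2OC(C)(C)C=Cc2c2oc3oc4c5C(OCC)CC(C)(C)Oc5c(OCC=C)cc4c3c(=O)c12 | intermediate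
20 | coumaronochromone with 5-OH, 5'-O-allyl and 2,2-dimethyl-2H-pyrans fused at O-7/C-8 and at O-4'/C-3' | Oc1cc2OC(C)(C)C=Cc2c2oc3oc4c5C=CC(C)(C)Oc5c(OCC=C)cc4c3c(=O)c12 | intermediate
21 | 6-(3-methylbut-2-en-1-yl) derivative of 20 | Oc1c(CC=C(C)C)c2OC(C)(C)C=Cc2c2oc3oc4c5C=CC(C)(C)Oc5c(OCC=C)cc4c3c(=O)c12 | intermediate
22 | CNP0323631.0: coumaronochromone with 5-OH, 5'-OH, 6-prenyl and 2,2-dimethyl-2H-pyrans fused at O-7/C-8 and at O-4'/C-3' | Oc1c(CC=C(C)C)c2OC(C)(C)C=Cc2c2oc3oc4c5C=CC(C)(C)Oc5c(O)cc4c3c(=O)c12 | target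

**Totals**
Total step count: 15. Longest linear sequence: 11 steps (steps 1–4 or 5–8, then 9–15).

**Steps most likely to fail**

Step 13 (the proposed annulation). The aryloxocarbenium ion may lose a proton back to the enol ether, or be consumed by oligomerisation of the vinyl ether, faster than it is trapped and ring-closed; the final loss of ethanol may also be incomplete. Fallback: the 4'-phenol 16 would be etherified with 3-chloro-3-methylbut-1-yne (K2CO3, KI, CuI, acetone) to the 4'-O-(2-methylbut-3-yn-2-yl) ether F1. Heating F1 in xylene at about 140 °C should bring about the aryl propargyl ether Claisen rearrangement, 1,5-hydrogen shift and oxa-6π electrocyclisation, closing the same pyran onto C-3', the only free ortho position. The allyl ether on O-5' rearranges only at clearly higher temperature. This rejoins the route at 20.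

Step 14 (C-prenylation). O-Alkylation of the chelated phenoxide may compete with C-alkylation, and conversion of the weakly nucleophilic chelate may be low. Fallback: 20 would be O-alkylated on purpose (prenyl bromide, K2CO3, DMF) to the 5-O-prenyl ether F2. Treating F2 with montmorillonite K10 clay in CH2Cl2 at 0 °C should then induce the known 1,3-shift of aryl prenyl ethers to the ortho carbon; the para position C-8 is blocked, so only C-6 is available. This rejoins the route at 21.

Step 12 (O-vinylation). C–O coupling at the hindered, catechol-type 4'-phenol may be sluggish, and carbonate at 80 °C may open the pyranone ring. Fallback: 16 would be alkylated at O-4' with 2-bromo-2-methylpropanoic acid (Cs2CO3, MeCN, 60 °C) to the 2-aryloxy-2-methylpropanoic acid F3. Oxidative decarboxylation of F3 with Pb(OAc)4 in benzene/AcOH, the established conversion of α-alkoxy acids into α-acetoxy ethers, should give the acetoxy ketal 18 directly. The route is rejoined at 18, in the second stage of step 13.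

Further compounds
F1 | step 13 | 4'-O-(2-methylbut-3-yn-2-yl) ether of 16 | Oc1cc2OC(C)(C)C=Cc2c2oc3oc4cc(OC(C)(C)C#C)c(OCC=C)cc4c3c(=O)c12
F2 | step 14 | 5-O-(3-methylbut-2-en-1-yl) ether of 20 | CC(C)=CCOc1cc2OC(C)(C)C=Cc2c2oc3oc4c5C=CC(C)(C)Oc5c(OCC=C)cc4c3c(=O)c12
F3 | step 12 | 2-methyl-2-(aryloxy)propanoic acid formed at O-4' of 16 | Oc1cc2OC(C)(C)C=Cc2c2oc3oc4cc(OC(C)(C)C(O)=O)c(OCC=C)cc4c3c(=O)c12
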